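Each starting material that reacts takes one second substrate by either route, so the second substrate left, bound forms apart, is what has gone in minus target minus uncatalysed product, and the readings of zeta give it at each time of reading.

| flask | starting material | second substrate | free enzyme | remark | time |
|---|---|---|---|---|---|
| zeta | 0.10 M | 1.5 equiv | 0.01 mol% | run made earlier |  |
| beta | 0.15 M | 1.5 equiv | 0.01 mol% | run made earlier |  |
| west | 0.10 M | 1.50 equiv (fed, over 10 h) | 0.01 mol% | all else is in the flask from the start; the feed brings no volume worth counting | 12 h |
| south-east | 0.10 M (fed, over 10 h) | 1.50 equiv | 0.01 mol% | all else is in the flask from the start; the feed brings no volume worth counting | 12 h |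
| north-east | 0.10 M | 1.50 equiv | 0.01 mol% | everything together at the start | 12 h |

| run | time / h | target / % | uncatalysed product / % | starting material / % |
|---|---|---|---|---|
| zeta | 1.00 | 11.1 | 33.0 | 49.9 |
| zeta | 1.50 | 12.6 | 41.1 | 34.8 |
| zeta | 2.50 | 19.1 | 47.9 | 20.2 |
| zeta | 4.00 | 24.7 | 56.7 | 9.7 |
| zeta | 8.00 | 29.2 | 60.5 | 1.5 |
| zeta | 12.0 | 31.0 | 62.4 | 1.4 |
| beta | 0.250 | 5.2 | 17.7 | 77.0 |
| beta | 0.667 | 7.4 | 34.6 | 50.7 |
| beta | 1.33 | 13.0 | 48.4 | 29.3 |
| beta | 2.00 | 19.4 | 55.3 | 18.3 |
| beta | 3.00 | 22.4 | 60.2 | 9.7 |
| beta | 4.00 | 25.5 | 61.9 | 5.6 |

(readings scatter by 1 percentage point)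

- the flask with the highest share of target in target plus uncatalysed product ("all alike" if they lie within 1.5 percentage points) (west / south-east / north-east / all alike)
- share of target in target plus uncatalysed product at the end, west
- share of target in target plus uncatalysed product at the end, south-east
- share of target in target plus uncatalysed product at the end, north-east

In zeta from 4.00 h to 12.0 h, starting material falls from 9.7% to 1.4%. If both routes are then first order in it, it cancels from their ratio; if the enzyme route also goes without regard to second substrate, then at fixed enzyme loading the selectivity factor, target gained per uncatalysed product gained, is a crossover concentration divided by second substrate. Over that stretch zeta gains 6.3 percentage points of target and 5.7 points of uncatalysed product at a mean second substrate of 0.0626 M. The second substrate at which the two routes run equal therefore reads 0.0692 M, with the scatter of the readings in it.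

Even with nothing consumed, west's second substrate averages 0.0750 M over the feed. This reckoning therefore puts west's share near half, above the 33.2% that zeta gives and north-east should repeat.

The forecast gives 37% for west, 35% for south-east and 33% for north-east, lower for west than this reckoning: “West is a tentative pick.”

West ends at 54.3%, south-east at 40.6% and north-east at 34.3%, so west leads.

second complex → free enzyme + target (k = 100 min⁻¹); first complex → loaded enzyme + first product (k = 54.0 min⁻¹); second substrate + loaded enzyme ⇌ second complex (K = 19.0 L mol⁻¹, k = 1700 L mol⁻¹ min⁻¹); starting material + second substrate → uncatalysed product (k = 0.0600 L mol⁻¹ min⁻¹); starting material ⇌ dormant form (K = 0.590, k = 0.00220 min⁻¹); starting material + free enzyme ⇌ first complex (K = 12.0 L mol⁻¹, k = 3100 L mol⁻¹ min⁻¹) Between 6.00 h and 10.0 h, west's second substrate rises from 26.0% to 48.6% of its charge, a mean of 0.0560 M. The crossover over that mean gives 1.24, and west's gains stand at 1.17. In south-east from 10.0 h to 12.0 h, the mean is 0.0687 M, so the crossover gives 1.01, and the gains stand at 1.02.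

All runs were generated by integration on assumed constants; scatter was added.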